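**Retrosynthetic overview**
- Target 9 ⇐ chelation-assisted O-demethylation of 5-methoxy-2-pentadecylchromone 8.
- 8 ⇐ cut inside the side chain between C8' and C9' (chain numbered from chromone C2): anodic decarboxylative cross-coupling (mixed Kolbe electrolysis) of chromone-nonanoic acid 6 with octanoic acid 7, joining two carbons of like polarity.
- Enabling feature: C8' and C9' lie in an unbranched (CH2)n segment with no heteroatom or branch nearby, so both radicals are unstabilised primary alkyl radicals that couple and are not oxidised further. The electron-poor 4H-chromen-4-one (benzo-γ-pyrone) ring sits seven CH2 groups away, with its peri 5-OH masked as OMe, and is inert at the anode.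
- 6 ⇐ the pyranone ring, the only ring formed (the benzene ring comes from 1), by Baker–Venkataraman rearrangement and cyclodehydration of aryl ester 3, made from 2'-hydroxy-6'-methoxyacetophenone 1 and monomethyl sebacate 2.

Key step: step 3

Remark: the target has no stereocentre and no stereogenic double bond, so it is achiral and exists as one stereoisomer; no stereocontrol is required.

**Step 1**
Reactants: 1 2'-hydroxy-6'-methoxyacetophenone; 2 sebacic acid monomethyl ester (10-methoxy-10-oxodecanoic acid)
Product: 3 1-(2-acetyl-3-methoxyphenyl) 10-methyl decanedioate
Conditions: DCC (1.1 equiv), DMAP (0.1 equiv), CH2Cl2, 0 °C → rt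
Reagents that add atoms: none
Why: Steglich esterification; DCC activates the acid as the O-acylisourea and DMAP relays the acyl group to the hydrogen-bonded phenol, while the aryl ketone and the remote methyl ester are inert.

**Step 2**
Reactants: 3 1-(2-acetyl-3-methoxyphenyl) 10-methyl decanedioate
Product: 6 9-(5-methoxy-4-oxo-4H-chromen-2-yl)nonanoic acid, via diketone ester 4 (not isolated), via chromone methyl ester 5 (not isolated)
Conditions: KOtBu (2.5 equiv), THF, 0 °C → rt; then AcOH/6 M aq HCl, 90 °C
Reagents that add atoms: water, O
Why: Baker–Venkataraman rearrangement (the acetyl enolate takes the acyl group from the aryl ester oxygen through a six-membered transition state) should give the 1,3-diketone; hot aqueous acid then closes the γ-pyrone by cyclodehydration and hydrolyses the methyl ester in the same operation, avoiding hydroxide, which would open the pyrone.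

**Step 3**
Reactants: 6 9-(5-methoxy-4-oxo-4H-chromen-2-yl)nonanoic acid; 7 octanoic acid
Product: 8 5-methoxy-2-pentadecyl-4H-chromen-4-one
Conditions: 7 (6 equiv), KOH (5 mol% of total acid), MeOH, undivided cell, Pt anode/Pt cathode, constant current ca. 0.2 A cm⁻², 40–45 °C, ca. 1.3 F per mol of total acid, stopped while still weakly acidic
Reagents that add atoms: none
Why: Mixed (crossed) Kolbe electrolysis: both carboxylates are discharged at the platinum anode by one-electron oxidation, the acyloxy radicals lose CO2, and the n-heptyl radical and the 8-(5-methoxy-4-oxo-4H-chromen-2-yl)octyl radical, formed side by side at high stationary concentration in the anode layer, combine to the C8'–C9' bond while protons are reduced to H2 at the cathode. The closest known reaction type is the crossed Kolbe coupling of a fatty acid with an ω-functionalised alkanoic acid, as used in fatty-acid and pheromone chain assembly; here it is a decarboxylative radical–radical union of two carbons of like polarity. No ring is closed and no stereocentre is formed, so no stereocontrol is needed. Hetero- over homo-coupling is statistical and is secured by the sixfold excess of cheap 7, so that the valuable radical from 6 should meet mainly heptyl radicals; the excess ends up as tetradecane, which is unpolar and should separate readily from the chromone on silica. The radical pathway is secured over the cationic (Hofer–Moest) pathway by the two unbranched, heteroatom-free α-carbons, smooth platinum, high current density and the weakly acidic methanol electrolyte. Chemoselectivity is secured by the electron-poor benzo-γ-pyrone with its phenol masked as the methyl ether and by the carboxylate layer that occupies the anode at high current density; the C2=C3 double bond, fully substituted at C2 and seven CH2 groups from the radical centre, is not a competitive radical acceptor.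

**Step 4**
Reactants: 8 5-methoxy-2-pentadecyl-4H-chromen-4-one
Product: 9 5-hydroxy-2-pentadecyl-4H-chromen-4-one
Conditions: BCl3 (1 M in CH2Cl2, 2.5 equiv), CH2Cl2, −78 → 0 °C; then H2O, rt
Reagents that add atoms: none
Why: Chelation-directed Lewis-acid ether cleavage; boron binds the C4 carbonyl and the peri 5-methoxy oxygen in a six-membered chelate, chloride removes the methyl group by SN2, and hydrolysis of the boron chelate should release the hydrogen-bonded phenol, with the alkyl chain and the pyrone untouched.

**Compound list**
1 | 2'-hydroxy-6'-methoxyacetophenone (1-(2-hydroxy-6-methoxyphenyl)ethan-1-one) | CC(=O)c1c(O)cccc1OC | starting material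
2 | sebacic acid monomethyl ester (10-methoxy-10-oxodecanoic acid) | COC(=O)CCCCCCCCC(=O)O | starting material
3 | 1-(2-acetyl-3-methoxyphenyl) 10-methyl decanedioate | COC(=O)CCCCCCCCC(=O)Oc1cccc(OC)c1C(C)=O | intermediate
4 | methyl 12-(2-hydroxy-6-methoxyphenyl)-10,12-dioxododecanoate (diketone ester) | COC(=O)CCCCCCCCC(=O)CC(=O)c1c(O)cccc1OC | intermediate
5 | methyl 9-(5-methoxy-4-oxo-4H-chromen-2-yl)nonanoate (chromone methyl ester) | COC(=O)CCCCCCCCc1cc(=O)c2c(OC)cccc2o1 | intermediate
6 | 9-(5-methoxy-4-oxo-4H-chromen-2-yl)nonanoic acid | OC(=O)CCCCCCCCc1cc(=O)c2c(OC)cccc2o1 | intermediate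
7 | octanoic acid | CCCCCCCC(=O)O | starting material
8 | 5-methoxy-2-pentadecyl-4H-chromen-4-one | CCCCCCCCCCCCCCCc1cc(=O)c2c(OC)cccc2o1 | intermediate
9 | 5-hydroxy-2-pentadecyl-4H-chromen-4-one | CCCCCCCCCCCCCCCc1cc(=O)c2c(O)cccc2o1 | target

**Step count**
Total steps: 4. Longest linear sequence: 4 steps (1/2 → 3 → 6 → 8 → 9).

**Steps most likely to fail**

Step 3 (key step). The anode may oxidise the methoxy-substituted benzopyranone or passivate. The radicals may be oxidised on to cations (ethers and alkenes instead of the coupled chain), or too much of the valuable acid may be lost to homo-coupling. The fallback sets out from compound 6 and comes back at compound 8. Acid 6 would be esterified with N-hydroxyphthalimide (DIC, cat. DMAP, CH2Cl2) to the redox-active ester 1,3-dioxoisoindolin-2-yl 9-(5-methoxy-4-oxo-4H-chromen-2-yl)nonanoate F1. F1 would then be coupled with di-n-heptylzinc under nickel catalysis (NiCl2·glyme, 4,4'-di-tert-butyl-2,2'-bipyridine, THF/DMF, rt). This decarboxylative Negishi-type alkyl–alkyl coupling uses an organozinc, which the chromone carbonyl tolerates, and should give 8.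

Step 2. During the base stage the remote methyl ester may undergo intermolecular Claisen condensation or transesterification. In the hot acid the ester hydrolysis may stay incomplete or the 5-methyl ether may be partly cleaved. The fallback sets out from compound 1 and comes back at compound 6; it carries the future carboxyl group as a terminal alkene instead of an ester.
- Compound 1 would be acylated with commercial undec-10-enoyl chloride (pyridine, CH2Cl2) to 2-acetyl-3-methoxyphenyl undec-10-enoate F2.
- Baker–Venkataraman rearrangement (KOtBu, THF) would give 1-(2-hydroxy-6-methoxyphenyl)tridec-12-ene-1,3-dione F3.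
- Mild cyclodehydration (cat. H2SO4, AcOH) would give 2-(dec-9-en-1-yl)-5-methoxy-4H-chromen-4-one F4.
- Lemieux–Johnson cleavage (cat. OsO4, NaIO4, 2,6-lutidine, dioxane/H2O) should attack the accessible terminal alkene in preference to the electron-poor C2=C3 bond and give 9-(5-methoxy-4-oxo-4H-chromen-2-yl)nonanal F5.
- Pinnick oxidation (NaClO2, NaH2PO4, 2-methyl-2-butene, tBuOH/H2O) would give acid 6.

Step 1. O-acylation of the intramolecularly hydrogen-bonded, doubly ortho-flanked phenol may be slow, so that the O-acylisourea rearranges to the unreactive N-acylurea. The fallback sets out from compounds 1 and 2 and comes back at compound 4; it bypasses the aryl ester and the acyl migration. Acid 2 would be converted with oxalyl chloride (cat. DMF, CH2Cl2) into methyl 10-chloro-10-oxodecanoate F6. F6 would be added at −78 °C to the dilithium dianion of 1 (LiHMDS, 3 equiv, THF), so that the enolate carbon is acylated directly to diketone ester 4. Compound 4 is then taken through the acid stage of step 2.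

**Further compounds**
F1 | step 3 | 1,3-dioxoisoindolin-2-yl 9-(5-methoxy-4-oxo-4H-chromen-2-yl)nonanoate | O=C(CCCCCCCCc1cc(=O)c2c(OC)cccc2o1)ON1C(=O)c2ccccc2C1=O
F2 | step 2 | 2-acetyl-3-methoxyphenyl undec-10-enoate | C=CCCCCCCCCC(=O)Oc1cccc(OC)c1C(C)=O
F3 | step 2 | 1-(2-hydroxy-6-methoxyphenyl)tridec-12-ene-1,3-dione | C=CCCCCCCCCC(=O)CC(=O)c1c(O)cccc1OC
F4 | step 2 | 2-(dec-9-en-1-yl)-5-methoxy-4H-chromen-4-one | C=CCCCCCCCCc1cc(=O)c2c(OC)cccc2o1
F5 | step 2 | 9-(5-methoxy-4-oxo-4H-chromen-2-yl)nonanal | O=CCCCCCCCCc1cc(=O)c2c(OC)cccc2o1
F6 | step 1 | methyl 10-chloro-10-oxodecanoate | COC(=O)CCCCCCCCC(=O)Cl
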